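**Retrosynthetic overview**

- Feature: the single ring is a 1,4-benzoquinone with oxygen on C1, C2 and C4, methyl on C5 and henicosyl on C6. Without the C1 oxygen, the C2 and C4 oxygens are meta on a benzene ring next to adjacent methyl and alkyl groups. This is 5-henicosyl-4-methylresorcinol, the fold of a docosanoyl tetraketide whose last unit is a methylmalonate.
- Endgame: methoxyquinone ⇐ O-methylation of the C2 hydroxyl ⇐ para-oxidation of the resorcinol at C1 ⇐ loss of isobutene and CO2 from a quaternary cyclohexenedione tert-butyl ester.
- Key disconnection: ring bond C5–C6 (chain C2–C7) by intramolecular aldol condensation of tert-butyl 2-methyl-3,5,7-trioxooctacosanoate. This step forms the only ring.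
- Precursor: triketo ester ⇐ trianion acylation with methyl docosanoate (chain C6–C7) ⇐ dianion acylation with N-methoxy-N-methylacetamide (chain C4–C5) ⇐ C-methylated tert-butyl acetoacetate.

Key step: step 4

Assumption: compounds 2, 4, 6–9 and 11 are drawn as single keto tautomers although they should exist largely as enols. Compounds 2, 4, 6, 8 and 9 are racemic and 7 is a mixture of racemic diastereomers. This is of no consequence, because the target is achiral and each of these centres ends as an sp2 carbon.

**Route**

Step 1
Reactants: 1 tert-butyl acetoacetate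
Product: 2 tert-butyl 2-methyl-3-oxobutanoate
Conditions: MeI (1.05 equiv), K2CO3 (1.5 equiv), acetone, reflux
Reagents that add atoms: iodomethane, CI
Why: Acetoacetic ester alkylation of the stabilised enolate with one equivalent of MeI should stop at the mono-methyl compound because the tertiary enolate reacts more slowly; the new centre is racemic and epimerisable.

Step 2
Reactants: 2 tert-butyl 2-methyl-3-oxobutanoate; 3 N-methoxy-N-methylacetamide
Product: 4 tert-butyl 2-methyl-3,5-dioxohexanoate
Conditions: LiN(iPr)2 (2.2 equiv), THF, −78 → 0 °C; then 3 (0.9 equiv), −78 → −20 °C; aq. HCl (1 M), 0 °C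
Reagents that add atoms: none
Why: γ-Acylation of a β-keto ester dianion, in which the terminal carbanion adds to the Weinreb amide and the chelated tetrahedral adduct persists until the quench, so that neither over-addition nor proton transfer from the more acidic diketo ester can interfere.

Step 3
Reactants: 4 tert-butyl 2-methyl-3,5-dioxohexanoate; 5 methyl docosanoate
Product: 6 tert-butyl 2-methyl-3,5,7-trioxooctacosanoate
Conditions: 4 (2.2 equiv), LiN(iPr)2 (6.8 equiv), THF, −78 → 0 °C; then 5 (1 equiv) in THF, 0 °C → rt; aq. HCl (1 M), 0 °C
Reagents that add atoms: none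
Why: Claisen-type acylation of a 3,5-diketo ester trianion, which should react at its last-formed and most nucleophilic terminal carbanion (C6), with the second equivalent of trianion taking up the proton released by the more acidic triketo ester.

Step 4
Reactants: 6 tert-butyl 2-methyl-3,5,7-trioxooctacosanoate
Product: 8 tert-butyl 2-henicosyl-1-methyl-4,6-dioxocyclohex-2-ene-1-carboxylate, via aldol adduct 7 (not isolated)
Conditions: K2CO3 (2 equiv), MeOH–THF (1:1), 0 °C → rt; then AcOH (excess), 40 °C
Reagents that add atoms: none
Why: Proposed new method: carbonate deprotonates the doubly activated, methyl-bearing chain carbon C2, and this enolate adds to the C7 ketone in a 6-(enolexo)-exo-trig aldol closure that forms the C2–C7 bond and the only ring, after which acetic acid promotes loss of the tertiary hydroxyl toward C6 to give the conjugated cyclohexenedione, held as its enolised β-diketone. The closest known reaction type is the biomimetic aldol cyclisation of 3,5,7-triketo esters to resorcylates under carbonate or hydroxide; what is new is the methyl group on C2, which makes the ring carbon quaternary, so that enone and vinylogous-acid formation must drive the closure in place of immediate aromatisation. The quaternary carbon forms as a racemate without stereocontrol, which is harmless because it becomes a planar arene carbon in step 5. The step needs the C2-to-C7 aldol to beat Claisen attack of C6 on the ester, the alternative aldol of C8 on the C3 ketone, and pyrone or 4-pyranone closure. The tert-butyl ester is too hindered and too poor an acyl donor for the Claisen and lactone modes, the mild base leaves the singly activated C8 essentially un-enolised, and cyclising under basic conditions before any acid is added avoids cyclodehydration to the pyranone.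

Step 5
Reactants: 8 tert-butyl 2-henicosyl-1-methyl-4,6-dioxocyclohex-2-ene-1-carboxylate
Product: 10 5-henicosyl-4-methylbenzene-1,3-diol, via free β-keto acid 9 (not isolated)
Conditions: p-TsOH·H2O (0.1 equiv), toluene, 90 °C, N2 sweep
Reagents that add atoms: none
Why: Acid-catalysed loss of isobutene from the tert-butyl ester should free a β-keto acid that decarboxylates through the usual cyclic transition state to a dienol, which tautomerises irreversibly to the resorcinol (decarboxylative aromatisation), while both gases leave the hot solution and so cannot alkylate the arene.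

Step 6
Reactants: 10 5-henicosyl-4-methylbenzene-1,3-diol
Product: 11 6-henicosyl-2-hydroxy-5-methyl-1,4-benzoquinone
Conditions: (KSO3)2NO (2.5 equiv), KH2PO4 buffer (pH 6), Bu4NHSO4 (cat.), CH2Cl2–H2O, rt
Reagents that add atoms: potassium nitrosodisulfonate (Fremy's salt), [O]N(S(=O)(=O)[O-])S(=O)(=O)[O-].[K+].[K+]
Why: Teuber oxidation, in which the phenoxyl radical is trapped by a second equivalent of the nitroxide at the only unsubstituted ring carbon para to a hydroxyl (para to the hydroxyl beside the methyl group), and loss of HN(SO3K)2 should give the para-quinone with the other hydroxyl kept as a vinylogous acid.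

Step 7
Reactants: 11 6-henicosyl-2-hydroxy-5-methyl-1,4-benzoquinone
Product: 12 6-henicosyl-2-methoxy-5-methyl-1,4-benzoquinone
Conditions: MeOH–CH2Cl2 (3:1), H2SO4 (cat.), 40 °C
Reagents that add atoms: methanol, CO
Why: Acid-catalysed vinylogous Fischer esterification of the 2-hydroxy-1,4-quinone with methanol, which under equilibrating conditions should give the more stable 2-methoxy-para-quinone and has no other hydroxyl to touch.

**Compound list**

1 | tert-butyl acetoacetate (tert-butyl 3-oxobutanoate) | CC(=O)CC(=O)OC(C)(C)C | starting material
2 | tert-butyl 2-methyl-3-oxobutanoate (racemic) | CC(=O)C(C)C(=O)OC(C)(C)C | intermediate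
3 | N-methoxy-N-methylacetamide | CC(=O)N(C)OC | starting material
4 | tert-butyl 2-methyl-3,5-dioxohexanoate (racemic) | CC(=O)CC(=O)C(C)C(=O)OC(C)(C)C | intermediate
5 | methyl docosanoate | CCCCCCCCCCCCCCCCCCCCCC(=O)OC | starting material
6 | tert-butyl 2-methyl-3,5,7-trioxooctacosanoate (racemic) | CCCCCCCCCCCCCCCCCCCCCC(=O)CC(=O)CC(=O)C(C)C(=O)OC(C)(C)C | intermediate
7 | tert-butyl 2-henicosyl-2-hydroxy-1-methyl-4,6-dioxocyclohexane-1-carboxylate (racemic, mixture of diastereomers) | CCCCCCCCCCCCCCCCCCCCCC1(O)CC(=O)CC(=O)C1(C)C(=O)OC(C)(C)C | intermediate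
8 | tert-butyl 2-henicosyl-1-methyl-4,6-dioxocyclohex-2-ene-1-carboxylate (racemic) | CCCCCCCCCCCCCCCCCCCCCC1=CC(=O)CC(=O)C1(C)C(=O)OC(C)(C)C | intermediate
9 | 2-henicosyl-1-methyl-4,6-dioxocyclohex-2-ene-1-carboxylic acid (racemic) | CCCCCCCCCCCCCCCCCCCCCC1=CC(=O)CC(=O)C1(C)C(O)=O | intermediate
10 | 5-henicosyl-4-methylbenzene-1,3-diol | CCCCCCCCCCCCCCCCCCCCCc1cc(O)cc(O)c1C | intermediate
11 | 6-henicosyl-2-hydroxy-5-methyl-1,4-benzoquinone (3-henicosyl-5-hydroxy-2-methylcyclohexa-2,5-diene-1,4-dione) | CCCCCCCCCCCCCCCCCCCCCC1=C(C)C(=O)C=C(O)C1=O | intermediate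
12 | 6-henicosyl-2-methoxy-5-methyl-1,4-benzoquinone (3-henicosyl-5-methoxy-2-methylcyclohexa-2,5-diene-1,4-dione) | CCCCCCCCCCCCCCCCCCCCCC1=C(C)C(=O)C=C(OC)C1=O | target

**Summary**

Total step count: 7.
Longest linear sequence: 7 steps (1 to 12); 3 and 5 enter as purchased materials.

**Steps most likely to fail**

1. Step 4 (proposed new method). The aldol addition at the hindered, methyl-bearing carbon may revert faster than the adduct dehydrates. Material would then drain through slower closures (aldol of C8 onto the C3 ketone followed by aromatisation, or cyclodehydration to a 4-pyranone in the acid phase) or through retro-Claisen cleavage of the chain. The fallback uses known chemistry, sets out from 5 and rejoins the route at 10. Reduction of 5 with iBu2AlH (CH2Cl2, −78 °C) should give docosanal F1. Wittig olefination with 3-(triphenylphosphoranylidene)butan-2-one (toluene, reflux) should give (E)-3-methylpentacos-3-en-2-one F2. Michael addition of dimethyl malonate followed by Dieckmann closure (NaOMe, MeOH, reflux) should give methyl 6-henicosyl-5-methyl-2,4-dioxocyclohexane-1-carboxylate F3 as a mixture of diastereomers. Bromination–dehydrobromination (Br2, DMF, 0 → 80 °C) should aromatise it to methyl 6-henicosyl-2,4-dihydroxy-5-methylbenzoate F4. Saponification and decarboxylation (aq. NaOH, reflux; then HCl) should then give 10.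

2. Step 3. Proton transfer from the α-methylene of the ester, or from the more acidic acylated product, to the trianion may outrun C-acylation and stall the condensation. The C22 ester may also come out of solution in cold THF. The fallback sets out from 5 and 2 and rejoins at 6; it brings in the C7 ketone masked and joins the chain at C4–C5 by the same dianion acylation as step 2, so no trianion is needed. Claisen condensation of 5 with the lithium enolate of 3 (LiN(iPr)2, THF, −78 °C, two equivalents of enolate) should give N-methoxy-N-methyl-3-oxotetracosanamide F5. Ketalisation (ethane-1,2-diol, p-TsOH·H2O cat., benzene, Dean–Stark) should give 2-(2-henicosyl-1,3-dioxolan-2-yl)-N-methoxy-N-methylacetamide F6. Acylation of the dianion of 2 with F6 should give tert-butyl 6-(2-henicosyl-1,3-dioxolan-2-yl)-2-methyl-3,5-dioxohexanoate F7. Mild deketalisation (pyridinium p-toluenesulfonate, acetone–H2O, 40 °C) should release 6.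

3. Step 6. Oxidation of the unprotected resorcinol may not stop cleanly at the hydroxyquinone: attack at the carbon between the two hydroxyls, over-oxidation and oxidative coupling of the electron-rich product are possible. The fallback sets out from 10 and rejoins at 12; it fixes the regiochemistry by substitution chemistry and avoids any free hydroxyquinone. Exhaustive O-methylation (Me2SO4, K2CO3, acetone, reflux) should give 1-henicosyl-3,5-dimethoxy-2-methylbenzene F8. Bromination (N-bromosuccinimide, MeCN, 0 °C) at the only free ring carbon para to a methoxy group should give 2-bromo-3-henicosyl-1,5-dimethoxy-4-methylbenzene F9. Bromine–lithium exchange, borylation and oxidation (n-BuLi, THF, −78 °C; B(OMe)3; H2O2, NaOH) should give 2-henicosyl-4,6-dimethoxy-3-methylphenol F10. Oxidative demethylation of this para-methoxyphenol with (NH4)2Ce(NO3)6 (MeCN–H2O, 0 °C) should give 12.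

**Further compounds**

F1 | step 4 | docosanal | CCCCCCCCCCCCCCCCCCCCCC=O
F2 | step 4 | (E)-3-methylpentacos-3-en-2-one | CCCCCCCCCCCCCCCCCCCCC/C=C(\C)C(C)=O
F3 | step 4 | methyl 6-henicosyl-5-methyl-2,4-dioxocyclohexane-1-carboxylate (mixture of diastereomers) | CCCCCCCCCCCCCCCCCCCCCC1C(C)C(=O)CC(=O)C1C(=O)OC
F4 | step 4 | methyl 6-henicosyl-2,4-dihydroxy-5-methylbenzoate | CCCCCCCCCCCCCCCCCCCCCc1c(C)c(O)cc(O)c1C(=O)OC
F5 | step 3 | N-methoxy-N-methyl-3-oxotetracosanamide | CCCCCCCCCCCCCCCCCCCCCC(=O)CC(=O)N(C)OC
F6 | step 3 | 2-(2-henicosyl-1,3-dioxolan-2-yl)-N-methoxy-N-methylacetamide | CCCCCCCCCCCCCCCCCCCCCC1(CC(=O)N(C)OC)OCCO1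
F7 | step 3 | tert-butyl 6-(2-henicosyl-1,3-dioxolan-2-yl)-2-methyl-3,5-dioxohexanoate (racemic) | CCCCCCCCCCCCCCCCCCCCCC1(CC(=O)CC(=O)C(C)C(=O)OC(C)(C)C)OCCO1
F8 | step 6 | 1-henicosyl-3,5-dimethoxy-2-methylbenzene | CCCCCCCCCCCCCCCCCCCCCc1cc(OC)cc(OC)c1C
F9 | step 6 | 2-bromo-3-henicosyl-1,5-dimethoxy-4-methylbenzene | CCCCCCCCCCCCCCCCCCCCCc1c(Br)c(OC)cc(OC)c1C
F10 | step 6 | 2-henicosyl-4,6-dimethoxy-3-methylphenol | CCCCCCCCCCCCCCCCCCCCCc1c(O)c(OC)cc(OC)c1C
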